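**Plan**
- Retrosynthesis: the catechol is taken back two oxidation levels to a cyclohex-4-ene-cis-1,2-diol (as its cyclic carbonate). The ring bonds C1–C2 and C3–C4 are then cut together, and last the ester C–O bond to the C21 alcohol.
- Enabling feature: C2 and C3 with their oxygens are a cis-enediol two-carbon unit (vinylene carbonate). The ester carbonyl with ring carbons C1, C6, C5 and C4 is a penta-2,4-dienoate, so the only ring of the target can arise in one [4+2] step.
- Forward order: the chain is joined first by esterification, the six-membered ring closes by Diels–Alder reaction, the carbonate is removed, and double alcohol oxidation with enolisation delivers the arene.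
- Stereochemistry: the target is achiral. The three stereocentres of the cycloadduct (cis fusion from the Z-dienophile, ester cis by endo addition) are racemic, need no control and vanish on aromatisation.

Key step: step 2

Remark on the chemistry: the cycloadduct and the diol are written as the endo-derived all-cis racemates; an exo epimer at the ester-bearing carbon, if formed, is carried through unseparated, since aromatisation removes all three stereocentres.

Step 1
Reactants: 1 (2E)-penta-2,4-dienoic acid; 2 1-heneicosanol
Product: 3 heneicosyl (2E)-penta-2,4-dienoate
Conditions: DCC (1.1 equiv), DMAP (0.1 equiv), BHT (trace), CH2Cl2, 0 °C → rt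
Reagents that add atoms: none
Why: Steglich esterification, in which the acid is activated as its O-acylisourea/acylpyridinium and captured by the unhindered primary alcohol under neutral, cold conditions that should leave the E-diene intact and unpolymerised.

Step 2
Reactants: 3 heneicosyl (2E)-penta-2,4-dienoate; 4 vinylene carbonate (1,3-dioxol-2-one)
Product: 5 heneicosyl (3aRS,4RS,7aSR)-2-oxo-3a,4,7,7a-tetrahydro-1,3-benzodioxole-4-carboxylate (all-cis, racemic)
Conditions: 4 (10 equiv, excess recovered by distillation), BHT (5 mol%), o-xylene, sealed tube, argon, 170 °C
Reagents that add atoms: none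
Why: A concerted, suprafacial thermal [4+2] Diels–Alder cycloaddition joins the two termini of the s-cis diene of 3 (the ester-bearing carbon and the CH2 end) to the two alkene carbons of 4, forming target bonds C1–C2 and C3–C4 at once. The closest known reactions are the thermal cycloadditions of vinylene carbonate with buta-1,3-dienes and with electron-poor dienes such as 2-pyrones, which need comparable temperatures. The cyclohexene ring closes by intermolecular [4+2] annulation, the central diene bond becoming the ring alkene and the dioxolanone arriving cis-fused. The two ring-fusion stereocentres are fixed cis by the Z geometry locked in the dienophile ring, and the ester-bearing centre is set relative to them by the endo transition state with the carbonate under the diene (all-cis); the exo epimer would serve equally. The only selectivity needed is cross-cycloaddition over dimerisation or radical polymerisation of the diene, which the large excess of the symmetrical dienophile (both alkene carbons identical, hence no regiochemical issue) and the BHT inhibitor should secure, while the E-configured, terminally unsubstituted diene reaches the s-cis conformer without strain.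

Step 3
Reactants: 5 heneicosyl (3aRS,4RS,7aSR)-2-oxo-3a,4,7,7a-tetrahydro-1,3-benzodioxole-4-carboxylate
Product: 6 heneicosyl (1RS,5SR,6RS)-5,6-dihydroxycyclohex-2-ene-1-carboxylate (all-cis, racemic)
Conditions: K2CO3 (0.2 equiv), MeOH–THF (1:1), 0 °C, 30 min; AcOH quench
Reagents that add atoms: none
Why: Base-catalysed transesterification (methanolysis) of the strained five-membered cyclic carbonate should be far faster than attack on the α-branched long-chain ester or α-deprotonation, releasing the cis-diol with the three stereocentres untouched.

Step 4
Reactants: 6 heneicosyl (1RS,5SR,6RS)-5,6-dihydroxycyclohex-2-ene-1-carboxylate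
Product: 8 Gentiside I (heneicosyl 2,3-dihydroxybenzoate), via cyclohexene-1,2-dione 7 (not isolated)
Conditions: DMSO (6 equiv), TFAA (4.5 equiv), CH2Cl2, −78 °C; then Et3N (10 equiv), −78 °C → rt; aq. NaHCO3 work-up
Reagents that add atoms: none
Why: Swern-type activated-DMSO oxidation converts both secondary alcohols to the 1,2-dione 7 without glycol cleavage, and 7, a β-keto ester with a skipped alkene, should enolise under Et3N toward C1 and toward C4 to give the aromatic catechol, erasing all stereocentres.

**Compound list**
1 | (2E)-penta-2,4-dienoic acid | OC(=O)/C=C/C=C | starting material
2 | 1-heneicosanol | CCCCCCCCCCCCCCCCCCCCCO | starting material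
3 | heneicosyl (2E)-penta-2,4-dienoate | CCCCCCCCCCCCCCCCCCCCCOC(=O)/C=C/C=C | intermediate
4 | vinylene carbonate (1,3-dioxol-2-one) | O=C1OC=CO1 | starting material
5 | heneicosyl (3aRS,4RS,7aSR)-2-oxo-3a,4,7,7a-tetrahydro-1,3-benzodioxole-4-carboxylate (all-cis, racemic, one enantiomer drawn) | O=C1O[C@H]2[C@@H](C(=O)OCCCCCCCCCCCCCCCCCCCCC)C=CC[C@H]2O1 | intermediate
6 | heneicosyl (1RS,5SR,6RS)-5,6-dihydroxycyclohex-2-ene-1-carboxylate (all-cis, racemic, one enantiomer drawn) | O[C@H]1[C@@H](C(=O)OCCCCCCCCCCCCCCCCCCCCC)C=CC[C@H]1O | intermediate
7 | heneicosyl 5,6-dioxocyclohex-2-ene-1-carboxylate (racemic, formed in the flask in step 4) | CCCCCCCCCCCCCCCCCCCCCOC(=O)C1C=CCC(=O)C1=O | intermediate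
8 | Gentiside I (heneicosyl 2,3-dihydroxybenzoate) | CCCCCCCCCCCCCCCCCCCCCOC(=O)c1cccc(O)c1O | target

**Count and risks**
Total steps: 4. Longest linear sequence: 4 steps (from 1 or 2 to 8).

The three steps most likely to fail are, in decreasing order of risk, steps 2, 3 and 4.

Step 2. The slow cycloaddition of an electron-poor diene with a moderate dienophile may be outrun by Diels–Alder dimerisation or radical polymerisation of the diene at 170 °C. The fallback keeps the same two bond formations but inverts the electron demand. It sets out from 3, which is heated with the electron-rich enediol acetonide 2,2-dimethyl-1,3-dioxole (toluene, BHT, sealed tube, about 140 °C) to give heneicosyl all-cis-2,2-dimethyl-3a,4,7,7a-tetrahydro-1,3-benzodioxole-4-carboxylate F1. Its acetonide is then cleaved with aqueous acetic acid in THF at about 50 °C, and the sequence comes back to the route at diol 6.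

Step 3. Under base, the ester enolate may expel the β-carbonate oxygen (E1cB elimination), or the heneicosyl ester may be exchanged for a methyl ester, possibly assisted by the neighbouring cis hydroxyl. The fallback reaches the same diol pattern with no base-labile protecting group. It sets out from 2, which is esterified (DCC, DMAP, CH2Cl2) with cyclohexa-2,5-diene-1-carboxylic acid, the Birch reduction product of benzoic acid, to give heneicosyl cyclohexa-2,5-diene-1-carboxylate F2. Upjohn mono-dihydroxylation of one of its two equivalent alkenes (OsO4 cat., NMO, acetone–water, 0 °C, stopped at partial conversion) should give heneicosyl (1RS,5RS,6SR)-5,6-dihydroxycyclohex-2-ene-1-carboxylate F3, with the diol expected mainly trans to the ester. F3 is oxidised under the conditions of step 4 and comes back to the route at dione 7, where the configurational difference from 6 has disappeared.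

Step 4. The electron-rich catechol, formed while activated DMSO is still present, may undergo methylthiomethylation, or the oxidation may stall at the α-hydroxy ketone. The fallback over-oxidises on purpose and then reduces. It sets out from 6, which is treated with excess 2-iodoxybenzoic acid (IBX, DMSO–THF, about 60 °C); this reagent oxidises vicinal diols to 1,2-diones without C–C cleavage and takes the resulting catechol on to the ortho-quinone heneicosyl 5,6-dioxocyclohexa-1,3-diene-1-carboxylate F4. Direct reduction with aqueous Na2S2O4 in the work-up comes back to the route at 8.

**Further compounds**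
F1 | step 2 | heneicosyl all-cis-2,2-dimethyl-3a,4,7,7a-tetrahydro-1,3-benzodioxole-4-carboxylate (racemic) | CC1(C)O[C@H]2[C@@H](C(=O)OCCCCCCCCCCCCCCCCCCCCC)C=CC[C@H]2O1
F2 | step 3 | heneicosyl cyclohexa-2,5-diene-1-carboxylate | CCCCCCCCCCCCCCCCCCCCCOC(=O)C1C=CCC=C1
F3 | step 3 | heneicosyl (1RS,5RS,6SR)-5,6-dihydroxycyclohex-2-ene-1-carboxylate (racemic) | O[C@H]1[C@H](C(=O)OCCCCCCCCCCCCCCCCCCCCC)C=CC[C@H]1O
F4 | step 4 | heneicosyl 5,6-dioxocyclohexa-1,3-diene-1-carboxylate | CCCCCCCCCCCCCCCCCCCCCOC(=O)C1=CC=CC(=O)C1=O
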